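The disconnection is the bond between the aryl ketone carbon and C2 of its 4,5-dichloropyrrole ring. The key step exploits the pyrrole N1–H beside C2: as its N-magnesium salt, 2,3-dichloropyrrole is acylated at its only free α-carbon, and the ketone is then shielded as a pyrrolide. It also exploits the phenol oxygen on the benzene carbon para to that ketone and ortho to the side chain, which is held in a δ-lactone with the side-chain carboxyl. The precursor is thus a hydroxy-dihydrocoumarin carbonyl chloride: in one flask the acid chloride gives the aryl ketone, then the same reagent opens the lactone to the second pyrrolyl ketone and frees the phenol.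

Key step: step 6

Remark: the target has no stereocentre. It is assumed that 2,3-dichloro-1H-pyrrole survives for some hours as a cold, dilute solution under argon.

Step 1
Reactants: 1 cyclohexane-1,3-dione; 2 methyl acrylate
Product: 3 methyl 3-(2,6-dioxocyclohexyl)propanoate
Conditions: NaOMe (0.1 equiv), MeOH, reflux; 1.0 equiv of 2
Reagents that add atoms: none
Why: Michael addition, in which the stabilised C2 enolate of the 1,3-dione adds to the acrylate β-carbon and one equivalent of acrylate should hold the reaction at mono-alkylation.

Step 2
Reactants: 3 methyl 3-(2,6-dioxocyclohexyl)propanoate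
Product: 5 5-hydroxychroman-2-one (5-hydroxy-3,4-dihydrocoumarin), via resorcinol ester 4 (not isolated)
Conditions: 10% Pd/C, mesitylene, reflux, Ar sweep; then TsOH·H2O (5 mol %), reflux
Reagents that add atoms: none
Why: Catalytic dehydrogenation of the enolised 2-alkylcyclohexane-1,3-dione should give the 2-alkylresorcinol with loss of one H2, and one of its two equivalent phenols then closes the six-membered aryl lactone by acid-catalysed transesterification with loss of methanol.

Step 3
Reactants: 5 5-hydroxychroman-2-one
Product: 7 3-(2-carboxyethyl)-2,4-dihydroxybenzoic acid, via ring-opened acid 6 (not isolated)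
Conditions: KHCO3 (6 equiv), H2O, CO2 (5 bar), 110 °C, sealed; then cold 3 M HCl to pH 1
Reagents that add atoms: carbon dioxide O=C=O; water O
Why: Aqueous Kolbe–Schmitt carboxylation, in which hot bicarbonate opens the lactone and the resorcinol anion is carboxylated ortho to one hydroxyl and para to the other; the two such positions are equivalent by symmetry, so only the 3-alkyl-2,4-dihydroxybenzoic acid should form.

Step 4
Reactants: 7 3-(2-carboxyethyl)-2,4-dihydroxybenzoic acid
Product: 9 5-hydroxy-2-oxochromane-6-carbonyl chloride, via lactone acid 8 (not isolated)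
Conditions: SOCl2 (3 equiv), DMF (cat.), PhMe, 60 °C; evaporate, use crude
Reagents that add atoms: thionyl chloride O=S(Cl)Cl
Why: Acid chloride formation with lactonisation, in which the aliphatic acid chloride forms first and acylates the free 4-hydroxyl in a six-membered ring (the 2-hydroxyl is held in the salicylic hydrogen bond), after which the aromatic acid should give an o-hydroxybenzoyl chloride stabilised by that same hydrogen bond.

Step 5
Reactants: 10 4,5-dichloro-1H-pyrrole-2-carboxylic acid
Product: 11 2,3-dichloro-1H-pyrrole
Conditions: Ag2CO3 (10 mol %), AcOH (5 mol %), DMSO, 100 °C, Ar; extract (pentane/Et2O), dry, exchange into cold PhMe, use at once as a solution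
Reagents that add atoms: none
Why: Silver-catalysed protodecarboxylation of a heteroaromatic α-carboxylic acid through the C2–silver species, with the product kept cold and dilute because α-chloropyrroles without an acceptor group degrade when concentrated.

Step 6
Reactants: 9 5-hydroxy-2-oxochromane-6-carbonyl chloride; 11 2,3-dichloro-1H-pyrrole
Product: 14 dihydrotetrachlorizine, via N-magnesio dichloropyrrole 12 (not isolated), via aroylpyrrole lactone 13 (not isolated)
Conditions: 11 (5.5 equiv), i-PrMgCl (5.3 equiv), THF/PhMe, 0 °C; add 9 in THF at −78 °C, then warm to rt; aq. NH4Cl, citric acid to pH 3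
Reagents that add atoms: none
Why: This is an Oddo acylation run twice in one flask: the N–Mg pyrrolide 12 attacks through C5, its only free α-carbon (C2 and C3 carry chlorine), first the aroyl chloride of 9 at −78 °C to form the aryl C(=O)–C2(pyrrole) bond of 13, then on warming the aryl ester carbonyl of the δ-lactone, which gives the second ketone and releases the phenoxide. The closest known reactions are the acylation of pyrrolylmagnesium halides with aroyl chlorides, the standard entry to 2-aroylpyrroles, and with esters or lactones. No ring is closed (the lactone ring is opened) and no stereocentre is formed. The step needs C- over N-acylation, mono-addition and the order chloride before lactone: the covalent N–Mg bond in toluene directs acylation to carbon and any N-acylpyrrole is itself an acyl donor that is funnelled to the C-acyl product, each ketone is deprotonated to its pyrrolide (the aryl ketone is also chelated by the ortho phenoxide) so that over-addition is blocked, and the acid chloride is far more electrophilic than the lactone. Because the lactone is still closed when the aroyl carbon is attacked, the oxygen para to that carbon is an ester oxygen and not a deactivating phenoxide. The first equivalent of 12 only deprotonates the hydrogen-bonded phenol of 9, and any aryl ester oligomer or quinoid ketene formed from that phenoxide is an acyl donor of the same kind that should converge on 13; three further equivalents are consumed as base, hence the excess.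

Compound list
1 | cyclohexane-1,3-dione | O=C1CCCC(=O)C1 | starting material
2 | methyl acrylate | C=CC(=O)OC | starting material
3 | methyl 3-(2,6-dioxocyclohexyl)propanoate | COC(=O)CCC1C(=O)CCCC1=O | intermediate
4 | methyl 3-(2,6-dihydroxyphenyl)propanoate | COC(=O)CCc1c(O)cccc1O | intermediate (not isolated)
5 | 5-hydroxychroman-2-one (5-hydroxy-3,4-dihydrocoumarin) | O=C1CCc2c(O)cccc2O1 | intermediate
6 | 3-(2,6-dihydroxyphenyl)propanoic acid (present as its potassium salt) | OC(=O)CCc1c(O)cccc1O | intermediate (not isolated)
7 | 3-(2-carboxyethyl)-2,4-dihydroxybenzoic acid | OC(=O)CCc1c(O)ccc(C(=O)O)c1O | intermediate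
8 | 5-hydroxy-2-oxochromane-6-carboxylic acid | O=C1CCc2c(O1)ccc(C(=O)O)c2O | intermediate (not isolated)
9 | 5-hydroxy-2-oxochromane-6-carbonyl chloride | O=C1CCc2c(O1)ccc(C(=O)Cl)c2O | intermediate
10 | 4,5-dichloro-1H-pyrrole-2-carboxylic acid | OC(=O)c1cc(Cl)c(Cl)[nH]1 | starting material
11 | 2,3-dichloro-1H-pyrrole | Clc1cc[nH]c1Cl | intermediate
12 | (2,3-dichloropyrrol-1-yl)magnesium chloride | Clc1ccn([Mg]Cl)c1Cl | intermediate (not isolated)
13 | (4,5-dichloro-1H-pyrrol-2-yl)(5-hydroxy-2-oxochroman-6-yl)methanone | O=C1CCc2c(O1)ccc(C(=O)c3cc(Cl)c(Cl)[nH]3)c2O | intermediate (not isolated)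
14 | dihydrotetrachlorizine, 1-(4,5-dichloro-1H-pyrrol-2-yl)-3-[3-(4,5-dichloro-1H-pyrrole-2-carbonyl)-2,6-dihydroxyphenyl]propan-1-one | O=C(CCc1c(O)ccc(C(=O)c2cc(Cl)c(Cl)[nH]2)c1O)c1cc(Cl)c(Cl)[nH]1 | target

Total step count: 6. Longest linear sequence: 5 steps (steps 1, 2, 3, 4 and 6); step 5 is a one-step side branch.

Steps most likely to fail

Step 6. The phenoxide of 9 may acylate another molecule of acid chloride faster than the pyrrolide attacks it, the pyrrolide may be acylated on nitrogen, or the reaction may stall at 13 because the chlorinated pyrrolide is too weak a nucleophile for the lactone. The fallback sets out from 7 and comes back at 14; it protects both phenols and makes both acyl donors acid chlorides. Permethylation of 7 (Me2SO4, K2CO3, acetone, reflux) should give methyl 2,4-dimethoxy-3-(3-methoxy-3-oxopropyl)benzoate F1. Saponification (LiOH, THF/H2O) should give 3-(2-carboxyethyl)-2,4-dimethoxybenzoic acid F2, and (COCl)2 with catalytic DMF in CH2Cl2 should give 3-(3-chloro-3-oxopropyl)-2,4-dimethoxybenzoyl chloride F3. Double Oddo acylation of 12 with F3 (PhMe/THF, −78 °C to rt) should give dihydrotetrachlorizine dimethyl ether F4, and BBr3 (CH2Cl2, −78 to 0 °C) should cleave both methyl ethers to give 14.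

Step 5. The acceptor-free α-chloropyrrole may oligomerise or oxidise during extraction and solvent exchange, so that no usable solution of 11 reaches step 6. The fallback sets out from 9 and comes back at 14; it brings in the chlorine atoms last. Pyrrole and i-PrMgCl give pyrrol-1-ylmagnesium chloride F5, which under the conditions of step 6 should convert 9 into 1-(1H-pyrrol-2-yl)-3-[2,6-dihydroxy-3-(1H-pyrrole-2-carbonyl)phenyl]propan-1-one F6. Acetylation (Ac2O, pyridine, 40 °C) should give 2-[3-oxo-3-(1H-pyrrol-2-yl)propyl]-4-(1H-pyrrole-2-carbonyl)-1,3-phenylene diacetate F7, in which the benzene ring is deactivated. Sulfuryl chloride (4.2 equiv, AcOH/Et2O, 0 °C) should chlorinate each 2-acylpyrrole at C4 and C5 to give dihydrotetrachlorizine diacetate F8, and K2CO3 in MeOH should remove the acetates to give 14.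

Step 4. The side-chain acid chloride may close onto the wrong (2-) hydroxyl or esterify a second molecule in place of ring closure, giving isomeric or oligomeric material. The fallback sets out from 5 and comes back at 8; it keeps the lactone closed throughout and replaces steps 3 and 4. Ortho-selective formylation of 5 (MgCl2, Et3N, paraformaldehyde, MeCN, reflux) at the only free position next to the phenol should give 5-hydroxy-2-oxochromane-6-carbaldehyde F9. Pinnick oxidation (NaClO2, NaH2PO4, 2-methyl-2-butene, t-BuOH/H2O) should then give 8 as an isolated compound, which SOCl2 converts into 9 as in step 4.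

Further compounds
F1 | step 6 | methyl 2,4-dimethoxy-3-(3-methoxy-3-oxopropyl)benzoate | COC(=O)CCc1c(OC)ccc(C(=O)OC)c1OC
F2 | step 6 | 3-(2-carboxyethyl)-2,4-dimethoxybenzoic acid | OC(=O)CCc1c(OC)ccc(C(=O)O)c1OC
F3 | step 6 | 3-(3-chloro-3-oxopropyl)-2,4-dimethoxybenzoyl chloride | O=C(Cl)CCc1c(OC)ccc(C(=O)Cl)c1OC
F4 | step 6 | dihydrotetrachlorizine dimethyl ether | O=C(CCc1c(OC)ccc(C(=O)c2cc(Cl)c(Cl)[nH]2)c1OC)c1cc(Cl)c(Cl)[nH]1
F5 | step 5 | pyrrol-1-ylmagnesium chloride | Cl[Mg]n1cccc1
F6 | step 5 | 1-(1H-pyrrol-2-yl)-3-[2,6-dihydroxy-3-(1H-pyrrole-2-carbonyl)phenyl]propan-1-one | O=C(CCc1c(O)ccc(C(=O)c2ccc[nH]2)c1O)c1ccc[nH]1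
F7 | step 5 | 2-[3-oxo-3-(1H-pyrrol-2-yl)propyl]-4-(1H-pyrrole-2-carbonyl)-1,3-phenylene diacetate | O=C(CCc1c(OC(C)=O)ccc(C(=O)c2ccc[nH]2)c1OC(C)=O)c1ccc[nH]1
F8 | step 5 | dihydrotetrachlorizine diacetate | O=C(CCc1c(OC(C)=O)ccc(C(=O)c2cc(Cl)c(Cl)[nH]2)c1OC(C)=O)c1cc(Cl)c(Cl)[nH]1
F9 | step 4 | 5-hydroxy-2-oxochromane-6-carbaldehyde | O=Cc1ccc2OC(=O)CCc2c1O
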